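**Assumption:** the target is read exactly as its SMILES, the achiral bis(2,3-dibromo-4,5-dihydroxyphenyl)methane; where a silyl group is needed for the furan alternative it is taken as triisopropylsilyl.

**Numbering used throughout:** 1 4-bromo-2-methoxyphenol; 2 benzyl bromide; 3 1-(benzyloxy)-4-bromo-2-methoxybenzene; 4 4-(benzyloxy)-3-methoxybenzaldehyde; 5 [4-(benzyloxy)-3-methoxyphenyl]lithium; 6 bis[4-(benzyloxy)-3-methoxyphenyl]methanol; 7 bis[4-(benzyloxy)-3-methoxyphenyl]methanone; 8 bis(4-hydroxy-3-methoxyphenyl)methanone; 9 bromine; 10 bis(3-bromo-4-hydroxy-5-methoxyphenyl)methanone; 11 bis(2,3-dibromo-4-hydroxy-5-methoxyphenyl)methanone; 12 bis(2,3-dibromo-4-hydroxy-5-methoxyphenyl)methanol; 13 bis(2,3-dibromo-4-hydroxy-5-methoxyphenyl)methane; 14 the target.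

## Analysis of the target

Compound 14 is a diarylmethane: two identical benzene rings joined through one CH2 carbon, with no stereocentre and no other ring. Numbered from the bridge, each ring carries the CH2 at C1, bromine at C2 and C3, hydroxyl at C4 and C5, and hydrogen only at C6. The sensitive parts are the two catechols, which oxidise readily to ortho-quinones, and the CH2 group para to the C4 hydroxyl, which can be drawn into quinone methide formation or ipso cleavage. The four C–Br bonds sit on electron-rich rings and rule out dissolving metals, catalytic hydrogenation and aryl anions next to bromine. The carbon skeleton is trivial; the difficulty is regiochemical, since four bromines must go to C2 and C3 of both rings and none to C6. A free catechol would activate C3, C6, C2 and the ipso carbon C1 all at once. The strategy rests on one feature of each ring: C3 is ortho to the C4 oxygen, C2 is para to the C5 oxygen, and C6 is only ortho to the C5 oxygen. If O4 is a free hydroxyl and O5 a methyl ether, the stronger donor claims C3 first and the ether then sends the second bromine para to itself, to C2. Because both rings are identical, all four C–Br bonds can be made in one operation on a symmetric core.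

## Retrosynthetic reasoning

**14 ⇒ 13.** The last bonds cut are the two O–CH3 bonds at O5. The free bis-catechol is the most oxidation-prone form of the molecule, and the O5 methyl groups are the element that steers the bromines, so they must survive every other operation. The forward step has to cleave two aryl methyl ethers next to a free hydroxyl without touching the C–Br bonds or the bridge; a boron trihalide at low temperature does this.

**13 ⇒ 11.** The bridging CH2 is traced back to a carbonyl group. This is a change of oxidation level, not a skeletal cut, and it is made because the ketone is what allows the bromination before it. The forward reaction must remove the carbonyl oxygen under conditions that spare aryl bromides and tolerate free, rather acidic bromophenols. An acid-mediated hydride transfer from a silane, passing through carbinol 12, meets both demands.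

**11 ⇒ 8 (key disconnection).** All four C–Br bonds, C3–Br and C2–Br of both rings, are cut together. Removing them here, and not earlier or later, leaves a precursor that is a plain symmetric diaryl ketone with no halogen, so everything before it can use organolithium chemistry freely. The forward reaction with bromine 9 must place the first bromine of each ring ortho to the free C4 hydroxyl (stage 10) and the second para to the C5 methoxy group. It must do so without ipso attack at C1 and without attack at the bridge. The carbonyl bridge answers the last two points: it makes C1 electron-poor and carries no benzylic hydrogen. Each ring of 8 has the substitution pattern of the 4-hydroxy-3-methoxyaryl carbonyl series, for which this order of bromination is established.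

**8 ⇒ 7.** The two phenolic O–H groups are traced back to benzyl ethers. The phenols must be masked for the carbanion chemistry that builds the bridge, and benzyl is chosen because it can be removed by a Lewis acid at low temperature while the methyl ethers, which must stay, are left alone.

**7 ⇒ 6 ⇒ 3 + 4.** The ketone is taken back to carbinol 6, and one aryl–C(bridge) bond is cut. Aldehyde 4 supplies one ring together with the bridge carbon; the other ring arrives as aryllithium 5, made from bromide 3. Cutting here, rather than attempting an acylation of an unfunctionalised ortho-methoxyphenol ring, fixes the point of attachment para to the benzyloxy group beyond doubt, because the carbon–lithium bond forms exactly where the carbon–bromine bond was.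

**3 ⇒ 1 + 2.** The O–benzyl bond is cut; phenol 1 already carries the bromine para to the hydroxyl, and benzyl bromide 2 supplies the protecting group.

## Alternatives that were turned down

**Alternative 1:** Each benzene ring is cut at C3–C4 and C5–C6, so that C4 and C5 with their oxygens come from vinylene carbonate A2. C3, C2, C1 and C6 come from a thiophene 1,1-dioxide, joined pairwise in bis(4,5-dibromo-1,1-dioxothiophen-3-yl)methane A1. In the forward sense each sulfone ring of A1 adds A2 across its two α-carbons and extrudes the sulfonyl bridge, closing two cis-fused dihydrocatechol carbonates in bis(6,7-dibromo-2-oxo-cis-3a,7a-dihydro-1,3-benzodioxol-5-yl)methane A3. On positional control this route is stronger than the chosen one: both bromines, both oxygens and the bridge are fixed by the building blocks and no directing effect has to be trusted. Against it stand three points. A1 is an electron-poor, halogenated bis-sulfone that must itself be made in several steps, and its oxidation to the dioxide level demands forcing peracid conditions. A2 is a sluggish dienophile that needs high temperature, at which the free α-position of A1 invites self-dimerisation. Most seriously, A3 is at the wrong oxidation level: the target needs loss of two hydrogens across C4–C5, whereas the easy path for a cis-dihydrocatechol derivative is β-elimination of one oxygen to a monophenol. Four stereocentres are also made only to be destroyed. The chosen route gives up the built-in regiochemistry but trades it for a one-step bromination with a close precedent and a precursor reached in four reliable steps.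

**Alternative 2:** Here each ring is cut at C1–C6 and C2–C3. 1,5-Dibromopenta-1,4-diyn-3-one A4 supplies C1, C2, the C2 bromine and the bridge carbon as a ketone, and two molecules of 2,3-dimethoxybuta-1,3-diene A5 supply C3 to C6 with both oxygens. The double Diels–Alder reaction should give bis(2-bromo-4,5-dimethoxycyclohexa-1,4-dien-1-yl)methanone A6, which a quinone oxidant would aromatise easily. In skeletal bonds per step this is stronger than the chosen route (four C–C bonds and both rings in one operation), and the symmetric diene removes any regiochemical question in the cycloaddition. Its weaknesses are elsewhere. A4 is a doubly activated bromoalkynyl ketone, a strong Michael acceptor of doubtful stability that has to be prepared and handled with care. A6 carries hydrogen, not bromine, at C3. The C3 bromine must therefore still be introduced by electrophilic substitution on a ring whose two oxygens are both methyl ethers and so do not distinguish C3 from C6. Repairing that would require a selective demethylation at O4 and then exactly the hydroxyl-directed bromination on which the chosen route is built. The alternative therefore borrows the chosen logic for half of the bromines while adding an unstable linchpin. The chosen route gets the same ketone-bridged core from shelf aromatics without it.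

**Alternative 3:** Each ring is cut at C1–C6 and C4–C5. 3,4-Dibromofuran A7 is elaborated to bis[3,4-dibromo-5-(triisopropylsilyloxy)furan-2-yl]methane A8, whose furan carbons become C1 to C4 with both bromines and the C4 oxygen in place. Methyl vinyl ketone A9 supplies C5 and C6. Lewis-acid-promoted cycloaddition, opening of the oxygen bridge and dehydration should give bis(5-acetyl-2,3-dibromo-4-hydroxyphenyl)methane A10. A peroxide oxidation of the ortho-hydroxy aryl ketone would then turn each acetyl group into the C5 hydroxyl. On two points this plan is stronger than the chosen one: no electrophilic bromination has to be selective, and the bridge is a CH2 from the start, so no deoxygenation is needed. Against it, A8 requires a methylene-bridged bis(dibromobutenolide), and β-bromobutenolides are prone to addition–elimination under the basic conditions needed to assemble and silylate them. The dibrominated silyloxyfuran is an electron-poor, hindered diene, and its substituted C2 terminus must form a fully substituted carbon with A9. Twofold benzannulation on such a substrate is a large extrapolation, so the risk sits in building the precursor as well as in the key step. The chosen strategy places its only real uncertainty in a single aromatic substitution whose directing effects agree with a known case.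

Key step: step 5

## Route

Step 1
Reactants: 1 4-bromo-2-methoxyphenol; 2 benzyl bromide
Product: 3 1-(benzyloxy)-4-bromo-2-methoxybenzene
Conditions: BnBr (1.1 equiv), K2CO3, DMF, rt
Reagents that add atoms: benzyl bromide 2, BrCc1ccccc1
Why: Williamson ether synthesis; the phenoxide of 1 displaces bromide from 2 by SN2, the aryl bromide is inert, and the acidic OH is masked before the lithiation.

Step 2
Reactants: 3 1-(benzyloxy)-4-bromo-2-methoxybenzene; 4 4-(benzyloxy)-3-methoxybenzaldehyde (O-benzylvanillin)
Product: 6 bis[4-(benzyloxy)-3-methoxyphenyl]methanol, via aryllithium 5 (not isolated)
Conditions: n-BuLi (1.05 equiv), THF, −78 °C; then 4, −78 → 0 °C; aq. NH4Cl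
Reagents that add atoms: none
Why: Bromine–lithium exchange at −78 °C is faster than ortho-lithiation or attack on the benzyl ether and puts the carbanion para to the benzyloxy group; 1,2-addition of 5 to the non-enolisable aldehyde 4 gives the benzhydrol, whose carbinol carbon bears two identical aryl groups and is not a stereocentre.

Step 3
Reactants: 6 bis[4-(benzyloxy)-3-methoxyphenyl]methanol
Product: 7 bis[4-(benzyloxy)-3-methoxyphenyl]methanone
Conditions: activated MnO2 (excess), CH2Cl2, rt
Reagents that add atoms: none
Why: MnO2 oxidation of a doubly benzylic secondary alcohol; the electron-rich benzhydrol oxidises readily, over-oxidation is impossible and the ethers are untouched.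

Step 4
Reactants: 7 bis[4-(benzyloxy)-3-methoxyphenyl]methanone
Product: 8 bis(4-hydroxy-3-methoxyphenyl)methanone
Conditions: BCl3 (4 equiv), C6HMe5 (6 equiv), CH2Cl2, −78 °C; then MeOH, −78 °C → rt; aq. work-up
Reagents that add atoms: none
Why: Lewis-acid debenzylation with pentamethylbenzene as a non-basic cation scavenger; at −78 °C the benzyl C–O bond ionises while the methyl ethers stay, the scavenger intercepts the benzyl cation before it can alkylate the electron-rich rings, and the ketone is not at risk as it would be under hydrogenolysis.

Step 5
Reactants: 8 bis(4-hydroxy-3-methoxyphenyl)methanone; 9 bromine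
Product: 11 bis(2,3-dibromo-4-hydroxy-5-methoxyphenyl)methanone, via dibromo ketone 10 (not isolated)
Conditions: Br2 (5 equiv), Fe powder (0.1 equiv), AcOH, rt then 55 °C; aq. NaHSO3
Reagents that add atoms: bromine 9, BrBr
Why: Electrophilic aromatic substitution through arenium ions, run on both rings at once. The free C4 hydroxyl is the strongest donor of each ring, so the first bromine per ring enters ortho to it at C3, which is also meta to the acyl group, and gives 10 without a catalyst. FeBr3, formed in the flask from Fe powder and 9, then activates bromine for the slower second substitution on the deactivated ring; the C5 methoxy group is the remaining uncommitted donor and directs para to itself, to C2, rather than to C6, which is only ortho to it and is flanked by the methoxy group and the carbonyl. The closest known reaction is the two-stage bromination of 4-hydroxy-3-methoxybenzaldehyde (vanillin) to its 5,6-dibromide, of which each ring of 8 is the aryl ketone analogue. No ring is closed and no stereocentre is formed. The selectivities needed are C3 before C2, C2 over C6, and ring substitution over ipso attack at C1 or attack at the bridge; the first two rest on O4 being free and O5 methylated, the third on the carbonyl bridge, which makes C1 electron-poor and has no benzylic hydrogen. The ortho bromines twist the rings out of conjugation with the carbonyl, so the second ring should react like the first, and a fifth bromine is not expected because C6 of a dibrominated ring is hindered and strongly deactivated.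

Step 6
Reactants: 11 bis(2,3-dibromo-4-hydroxy-5-methoxyphenyl)methanone
Product: 13 bis(2,3-dibromo-4-hydroxy-5-methoxyphenyl)methane, via tetrabromo carbinol 12 (not isolated)
Conditions: Et3SiH (6 equiv), TFA/CH2Cl2 (1:1), rt → 45 °C
Reagents that add atoms: none
Why: Ionic hydrogenation (silane–acid reduction of a diaryl ketone); the protonated carbonyl takes hydride to give 12, which ionises to a diarylmethyl cation stabilised by the para hydroxyl and takes a second hydride. Aryl C–Br bonds and methyl ethers are inert to silane and acid, and the acidic medium avoids the phenoxide formation that would deactivate the ketone towards a basic hydride.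

Step 7
Reactants: 13 bis(2,3-dibromo-4-hydroxy-5-methoxyphenyl)methane
Product: 14 bis(2,3-dibromo-4,5-dihydroxyphenyl)methane (target)
Conditions: BBr3 (6 equiv), CH2Cl2, −78 °C → rt, N2; then ice/H2O
Reagents that add atoms: none
Why: Lewis-acid cleavage of aryl methyl ethers; BBr3 binds the methoxy oxygen, assisted by the neighbouring hydroxyl, and bromide attacks the methyl carbon by SN2. The C–Br bonds and the CH2 bridge are untouched, and the step is placed last and run under N2 because the bis-catechol is prone to oxidation.

## Compound list

1 | 4-bromo-2-methoxyphenol | COc1cc(Br)ccc1O | starting material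
2 | benzyl bromide | BrCc1ccccc1 | starting material
3 | 1-(benzyloxy)-4-bromo-2-methoxybenzene | COc1cc(Br)ccc1OCc1ccccc1 | intermediate
4 | 4-(benzyloxy)-3-methoxybenzaldehyde (O-benzylvanillin) | COc1cc(C=O)ccc1OCc1ccccc1 | starting material
5 | [4-(benzyloxy)-3-methoxyphenyl]lithium | [Li]c1ccc(OCc2ccccc2)c(OC)c1 | intermediate (not isolated)
6 | bis[4-(benzyloxy)-3-methoxyphenyl]methanol | COc1cc(C(O)c2ccc(OCc3ccccc3)c(OC)c2)ccc1OCc1ccccc1 | intermediate
7 | bis[4-(benzyloxy)-3-methoxyphenyl]methanone | COc1cc(C(=O)c2ccc(OCc3ccccc3)c(OC)c2)ccc1OCc1ccccc1 | intermediate
8 | bis(4-hydroxy-3-methoxyphenyl)methanone | COc1cc(C(=O)c2ccc(O)c(OC)c2)ccc1O | intermediate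
9 | bromine | BrBr | starting material
10 | bis(3-bromo-4-hydroxy-5-methoxyphenyl)methanone | COc1cc(C(=O)c2cc(OC)c(O)c(Br)c2)cc(Br)c1O | intermediate (not isolated)
11 | bis(2,3-dibromo-4-hydroxy-5-methoxyphenyl)methanone | COc1cc(C(=O)c2cc(OC)c(O)c(Br)c2Br)c(Br)c(Br)c1O | intermediate
12 | bis(2,3-dibromo-4-hydroxy-5-methoxyphenyl)methanol | COc1cc(C(O)c2cc(OC)c(O)c(Br)c2Br)c(Br)c(Br)c1O | intermediate (not isolated)
13 | bis(2,3-dibromo-4-hydroxy-5-methoxyphenyl)methane | COc1cc(Cc2cc(OC)c(O)c(Br)c2Br)c(Br)c(Br)c1O | intermediate
14 | bis(2,3-dibromo-4,5-dihydroxyphenyl)methane (CNP0260813.0) | Oc1cc(Cc2cc(O)c(O)c(Br)c2Br)c(Br)c(Br)c1O | target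

## Step count and risk

Total step count: 7. Longest linear sequence: 7 steps (1 → 3 → 6 → 7 → 8 → 11 → 13 → 14); aldehyde 4 enters in step 2 as purchased.

**Key step (step 5).** The most likely failure is imperfect control of the second bromination on each ring. It could stall after three bromines on the deactivated, twisted ketone, or be accompanied by competing substitution at C6. Either leaves a mixture of closely related polybromides that is hard to separate. Ipso attack at C1 with loss of the acyl group is a lesser concern. The fallback inverts the order of the two brominations so that each is ruled by a single director. It sets out from 8. Acetylation (Ac2O, pyridine) gives bis(4-acetoxy-3-methoxyphenyl)methanone F1. With the phenol masked as a weakly donating ester, the methoxy group is the strongest donor, and bromination (9, NaOAc, AcOH) should go para to it to give bis(4-acetoxy-2-bromo-5-methoxyphenyl)methanone F2, as is known for O-acetylated 4-hydroxy-3-methoxybenzaldehyde. Methanolysis (K2CO3, MeOH) then frees bis(2-bromo-4-hydroxy-5-methoxyphenyl)methanone F3. In F3, C3 is the only open position ortho to the hydroxyl, and uncatalysed bromination with 9 in AcOH at room temperature returns to the route at 11.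

**Deoxygenation (step 6).** The carbonyl of 11 is flanked by two ortho-brominated, electron-poor rings, so protonation and the first hydride transfer may be too slow, and forcing the acid strength could start protodebromination of the bromophenol rings. The fallback separates hydride addition from ionisation and caps the phenols so that a basic hydride can be used. It sets out from 11. Methylation (MeI, K2CO3, acetone) gives bis(2,3-dibromo-4,5-dimethoxyphenyl)methanone F4. NaBH4 in THF/MeOH reduces it to bis(2,3-dibromo-4,5-dimethoxyphenyl)methanol F5, which ionises far more easily than a ketone is protonated. Et3SiH/TFA then gives bis(2,3-dibromo-4,5-dimethoxyphenyl)methane F6, and BBr3 cleaves all four methyl ethers, so the fallback rejoins the route at 14.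

**Final demethylation (step 7).** The risk lies in the free bis-catechol diarylmethane in the presence of strong Lewis and Brønsted acid and during work-up. The product may oxidise towards quinone or quinone methide, and the very electron-rich ring may undergo acid-promoted loss or shift of bromine. The fallback moves the demethylation to the ketone level, where the ring is deactivated and the catechol is less easily oxidised, and makes a reductive step the last one. It sets out from 11. BBr3 in CH2Cl2 gives bis(2,3-dibromo-4,5-dihydroxyphenyl)methanone F7, and ionic hydrogenation with Et3SiH/TFA then reduces the bridge and returns to the route at 14.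

**Debenzylation (step 4).** The likely failure is loss of selectivity between the benzyl and methyl ethers. Once the phenoxide is bound to boron, the neighbouring methoxy oxygen is held in a chelate and can be demethylated as well if the temperature rises. The fallback changes the protecting group to one removed by mild protic acid. It sets out from 1. MOMCl and i-Pr2NEt give 4-bromo-2-methoxy-1-(methoxymethoxy)benzene F8. Bromine–lithium exchange (n-BuLi, THF, −78 °C) followed by ethyl formate (0.5 equiv) gives the symmetric bis[3-methoxy-4-(methoxymethoxy)phenyl]methanol F9. MnO2 oxidation gives bis[3-methoxy-4-(methoxymethoxy)phenyl]methanone F10, and HCl in MeOH removes both acetals to return to the route at 8.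

## Further compounds

F1 | step 5 | bis(4-acetoxy-3-methoxyphenyl)methanone | COc1cc(C(=O)c2ccc(OC(C)=O)c(OC)c2)ccc1OC(C)=O
F2 | step 5 | bis(4-acetoxy-2-bromo-5-methoxyphenyl)methanone | COc1cc(C(=O)c2cc(OC)c(OC(C)=O)cc2Br)c(Br)cc1OC(C)=O
F3 | step 5 | bis(2-bromo-4-hydroxy-5-methoxyphenyl)methanone | COc1cc(C(=O)c2cc(OC)c(O)cc2Br)c(Br)cc1O
F4 | step 6 | bis(2,3-dibromo-4,5-dimethoxyphenyl)methanone | COc1cc(C(=O)c2cc(OC)c(OC)c(Br)c2Br)c(Br)c(Br)c1OC
F5 | step 6 | bis(2,3-dibromo-4,5-dimethoxyphenyl)methanol | COc1cc(C(O)c2cc(OC)c(OC)c(Br)c2Br)c(Br)c(Br)c1OC
F6 | step 6 | bis(2,3-dibromo-4,5-dimethoxyphenyl)methane | COc1cc(Cc2cc(OC)c(OC)c(Br)c2Br)c(Br)c(Br)c1OC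
F7 | step 7 | bis(2,3-dibromo-4,5-dihydroxyphenyl)methanone | O=C(c1cc(O)c(O)c(Br)c1Br)c1cc(O)c(O)c(Br)c1Br
F8 | step 4 | 4-bromo-2-methoxy-1-(methoxymethoxy)benzene | COCOc1ccc(Br)cc1OC
F9 | step 4 | bis[3-methoxy-4-(methoxymethoxy)phenyl]methanol | COCOc1ccc(C(O)c2ccc(OCOC)c(OC)c2)cc1OC
F10 | step 4 | bis[3-methoxy-4-(methoxymethoxy)phenyl]methanone | COCOc1ccc(C(=O)c2ccc(OCOC)c(OC)c2)cc1OC
A1 | alternative 1 | bis(4,5-dibromo-1,1-dioxothiophen-3-yl)methane | O=S1(=O)C=C(CC2=CS(=O)(=O)C(Br)=C2Br)C(Br)=C1Br
A2 | alternative 1 | vinylene carbonate (1,3-dioxol-2-one) | O=C1OC=CO1
A3 | alternative 1 | bis(6,7-dibromo-2-oxo-cis-3a,7a-dihydro-1,3-benzodioxol-5-yl)methane | C(C1=C[C@H]2OC(=O)O[C@H]2C(Br)=C1Br)C1=C[C@H]2OC(=O)O[C@H]2C(Br)=C1Br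
A4 | alternative 2 | 1,5-dibromopenta-1,4-diyn-3-one | O=C(C#CBr)C#CBr
A5 | alternative 2 | 2,3-dimethoxybuta-1,3-diene | COC(=C)C(=C)OC
A6 | alternative 2 | bis(2-bromo-4,5-dimethoxycyclohexa-1,4-dien-1-yl)methanone | O=C(C1=C(Br)CC(OC)=C(OC)C1)C1=C(Br)CC(OC)=C(OC)C1
A7 | alternative 3 | 3,4-dibromofuran | Brc1cocc1Br
A8 | alternative 3 | bis[3,4-dibromo-5-(triisopropylsilyloxy)furan-2-yl]methane | CC(C)[Si](Oc1oc(Cc2oc(O[Si](C(C)C)(C(C)C)C(C)C)c(Br)c2Br)c(Br)c1Br)(C(C)C)C(C)C
A9 | alternative 3 | methyl vinyl ketone | CC(=O)C=C
A10 | alternative 3 | bis(5-acetyl-2,3-dibromo-4-hydroxyphenyl)methane | CC(=O)c1cc(Cc2cc(C(C)=O)c(O)c(Br)c2Br)c(Br)c(Br)c1O
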